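The ratio I wanted for the flask was reagent supplied over reagent needed. I call it the budget ratio ρ, the uptake u times the time, divided by the charge times the demand d. Here u is the reagent built into products per minute, and d is the reagent built in per starting material charged.

| flask | starting material | gas | remark | time |
|---|---|---|---|---|
| Saturday's | 10 mM | 2.8 mM (held) | run made earlier |  |
| Friday's | 15 mM | 2.8 mM (held) | run made earlier |  |
| flask | 20 mM | 2.8 mM (held) |  | 4.0 min |

| run | time / min | side product B / % | target / % | side product A / % | isomer of the product / % | starting material / % |
|---|---|---|---|---|---|---|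
| Saturday's | 0.417 | 0.9 | 8.1 | 6.8 | 0.9 | 83.5 |
| Saturday's | 1.33 | 5.2 | 20.4 | 25.0 | 6.6 | 43.2 |
| Saturday's | 2.00 | 7.8 | 24.7 | 36.0 | 10.3 | 22.4 |
| Saturday's | 3.00 | 8.8 | 27.8 | 45.3 | 13.5 | 5.3 |
| Saturday's | 5.00 | 10.3 | 27.4 | 48.6 | 14.5 | 0 |
| Friday's | 0.417 | 0.8 | 6.8 | 4.6 | 0.5 | 86.3 |
| Friday's | 0.667 | 2.5 | 9.9 | 8.5 | 1.9 | 76.9 |
| Friday's | 1.33 | 7.5 | 17.0 | 18.8 | 5.4 | 51.8 |
| Friday's | 2.50 | 13.7 | 22.4 | 33.3 | 9.9 | 18.6 |
| Friday's | 5.00 | 16.4 | 25.5 | 44.1 | 14.1 | 0 |

(readings scatter by 0.3 percentage points)

- a species is counted by the starting material in it: one side product B counts as two
- at the start none of reagent is dissolved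
- candidate steps: target <-> isomer of the product; starting material + 2 reagent -> side product A; starting material + reagent -> target; starting material + target -> side product B; gas <-> reagent

* the species that holds most of what was charged as starting material, at 4.0 min (side product B / isomer of the product / starting material / target / side product A)
* the largest share itself, whichever of these holds it, in percent of the starting material charged

Counting target and isomer once, side product A twice and side product B a half, Friday's run gave u = 6.34 mM min⁻¹, averaged from the start to 2.50 min. I took gas uptake as the rate-limiting step, which was an assumption. The last readings gave d = 1.44 on Saturday and 1.36 on Friday, so d fell with the charge. Continuing that step gave 1.28 for the flask, and so ρ = 0.993.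

But u was not steady: Friday's run averaged 7.19 mM min⁻¹ from the start to 1.33 min, and Saturday's averaged 4.54 mM min⁻¹ from the start to 3.00 min, with 5.3% starting material left. So I distrusted the 0.700% of starting material left that ρ says, and expected more in the flask. Continuing the last readings of side product A the same way gave 39.6% and those of target gave 23.6%, both figures for a run read with its starting material at 0%, so I expected side product A to lead target in the flask.

The forecast named side product A at 37%, between 33% and 41%: “More concentrated runs therefore give less A and more B”.

The flask gave side product A at 37.6%, with 4.39% starting material left.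

target ⇌ isomer of the product (K = 0.530, k = 0.0123 s⁻¹); starting material + 2 reagent → side product A (k = 3030 M⁻² s⁻¹); starting material + reagent → target (k = 4.31 M⁻¹ s⁻¹); starting material + target → side product B (k = 0.448 M⁻¹ s⁻¹); gas ⇌ reagent, rate k5*(csat - [reagent]) (kL = 0.0750 s⁻¹) The same reckoning for this flask read at 2.5 min left 37.9% starting material, but the flask then held 26%, less than reckoned. The flask at 4.0 min had not come to rest. By 40.0 min starting material stood at 0%, reagent had gone from 2.22 mM to 2.80 mM, target read 24.1%, and side product A had gained 2.6 percentage points to reach 40.1%.

The runs are simulated from invented constants; the scatter is artificial.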